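The closed, stirred vessel starts with solid substrate and a solution free of it; eta is the asked flask itself, followed so far, and zeta is an earlier run with a larger charge.

| flask | solid substrate | remark | time |
|---|---|---|---|
| eta | 20 mM | the very flask that is asked about, followed so far |  |
| zeta | 40 mM | run made earlier |  |
| flask | 20 mM |  | 10 h |

- eta (time / min: solid substrate / %, starting material / %): 25.0: 94.8, 4.1; 50.0: 95.6, 4.5; 80.0: 94.4, 4.3; 90.0: 94.4, 3.7; 120: 93.7, 4.7
- zeta (time / h: solid substrate / %, starting material / %): 0.333: 98.4, 1.8; 0.667: 97.2, 1.6; 1.00: 97.6, 1.6; 2.00: 97.2, 2.4; 4.00: 96.8, 2.9

(scatter of a reading: 0.5 percentage points)

- solid substrate is a solid; its amount is given per volume of the solution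
- at the start none of the solid substrate is in solution
- what has only dissolved of solid substrate counts as not reacted
- starting material means what is dissolved; the solid is not counted in it
- the reaction counts as stopped when no species that holds the solid substrate changes by six tenths of a point or more over the second half of the time

- why nothing more happens at 10 h, or that something still does (for what has run out or reacted, a solid counts together with what of it has only dissolved) (all of the solid substrate has reacted / forward and back rates have come level / it is still moving)
- part of the solid substrate that has turned into other species by 10 h (what has only dissolved does not count)
- the starting material standing at 10 h, as a percentage of the solid substrate charged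

My own reckoning follows the rate of solid loss. In eta, solid leaves at 2.50 mM h⁻¹ on average up to the first reading, then at 0.139 mM h⁻¹ up to the last, a fall by a factor of 18.0. That first slowing comes with a level c(starting material): the mean reading is 0.852 mM in eta and 0.824 mM in zeta, which holds twice the charge. This dissolved ceiling, the saturation concentration as read from these scattered readings, stands in mM, so its share of the eta charge is 4.26 %.

Zeta later loses solid at 0.107 mM h⁻¹, a further factor of only 1.30, with a scatter of 0.0943 mM h⁻¹. Held at that rate, eta would lose 2.7 percentage points over the second half of the time, so I lean to still moving, weakly.

The forecast's answer is that it is still moving, with 4.5 % converted and 5 % dissolved, the last a little above my share: “Plenty of solid remains, so this should continue.”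

In the flask forward and back rates have come level, with 3.07 % converted and 4.68 % dissolved.

    starting material ⇌ target (K = 0.180, k = 0.680 h⁻¹)
    target ⇌ isomer of the product (K = 2.90, k = 0.180 h⁻¹)
    isomer of the product ⇌ starting material (k = 0.200 h⁻¹)
    solid substrate ⇌ starting material, rate k4*(cs4 - [starting material]) while solid is left; crystals form when [starting material] > cs4 (solubility = 0.940 mM, k = 3.80 h⁻¹)

Carried to the neighbouring flask charged with 5.0 mM, the reading 0.852 mM divided by that charge gives 17.0 %, and that flask shows 18.7 % starting material at 10.0 h, with 69.0 % still solid. Its conversion, 12.3 %, is larger as a share, but in mM it comes to 0.615 mM, against 0.614 mM in the asked flask.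

Readings and results are simulated for substances that don't exist, noise included.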